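Readings and results are calculated with constants of no real substance; the scatter is artificial.

The easy step is a subtraction: the substrate charged less the last reading is the target made.

| flask | substrate | partner | free catalyst | time |
|---|---|---|---|---|
| birch | 50.0 mM | 100 mM | 5.00 mM |  |
| alder | 30.0 mM | 80.0 mM | 5.00 mM |  |
| elm | 100 mM | 100 mM | 5.00 mM |  |
| maple | 50.0 mM | 40.0 mM | 5.00 mM | 92 min |

| run | time / min | [substrate] / mM |
|---|---|---|
| birch run | 3.7 | 47.6 |
| birch run | 7.0 | 45.9 |
| birch run | 13 | 42.4 |
| birch run | 25 | 38.6 |
| birch run | 48 | 34.9 |
| birch run | 92 | 33.2 |
| alder run | 3.7 | 29.1 |
| alder run | 7.0 | 27.2 |
| alder run | 13 | 25.3 |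
| alder run | 25 | 22.3 |
| alder run | 48 | 19.5 |
| alder run | 92 | 17.2 |
| elm run | 3.7 | 95.1 |
| elm run | 7.0 | 92.0 |
| elm run | 13 | 88.1 |
| elm run | 25 | 83.5 |
| elm run | 48 | 81.7 |
| elm run | 92 | 81.6 |

(readings scatter by 0.5 mM)

- Overall: substrate + partner -> target, with free catalyst as catalyst.
- Constant volume, constant temperature.
- The analysis sees a species whether free or bound.
- "The second partner" is partner.
- An order is taken over about fifteen percent of the charge, up and down.

- apparent order in [substrate] of the starting rate, round the charge of the birch run (the rate where two percent of its substrate have turned into target) (one fixed amount of target, the same in the runs compared)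
- apparent order in [partner] of the starting rate, round the charge of the birch run (the rate where two percent of its substrate have turned into target)
- substrate in the maple run at 92 min, as a share of the substrate charged

I build a ladder of times, fastest first. By 7.0 min the birch run has lost 8.20 % of its substrate, the alder run 9.33 % and the elm run 8.00 %. Elm and birch share a partner charge, so I read a substrate order of 0.964. The alder run has less partner and less substrate, and it loses a larger fraction, so with a substrate order near one I read a partner order near zero, roughly.

The first rung is the time in which the early rate would make the target of the last reading. It is 16.1 min for elm, 28.7 min for birch and 32.0 min for alder, so elm's is shorter than the other two. The next rung is emptying the charge at that early rate, 85.4 min for birch, which is longer than either birch's or alder's first rung. So these flasks slow down with substrate left.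

Elm has twice birch's substrate but makes 1.10 times birch's target by the last reading. So I divide by partner instead. Birch gives 16.8 %, alder 16.0 % and elm 18.4 %. I carry the target made by the last reading as a fraction of the partner charged, the partner yield.

In the maple run partner is the limiting reagent, which allows 80.0 % of the substrate to turn. Birch's yield gives my own reckoning:

substrate left = 1 − partner yield × partner charged / substrate charged = 86.6 %

Alder is still falling at its last reading, so I hold this figure as a high one.

The forecast gives order 1 in substrate, order 0 in partner and 69 % of the maple substrate left at 92 min, on the ground “Maple should resemble birch, stalling near 15–17 mM converted”. My figure differs from it.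

The maple run holds 77.2 % of its substrate charge at 92 min, and the orders round the birch charge are 0.88 in substrate and 0.095 in partner.

    free catalyst + substrate ⇌ catalyst-substrate complex, settled at all times (3.080 M⁻¹)
    free catalyst + partner ⇌ catalyst-reagent complex, settled at all times (10.90 M⁻¹)
    catalyst-substrate complex + catalyst-reagent complex → target + 2 free catalyst (942.0 M⁻¹ min⁻¹)
    2 partner → lost reagent (0.2718 M⁻¹ min⁻¹)
    catalyst-substrate complex → spent catalyst + substrate (0.1812 min⁻¹)

My figure stands above the result and the forecast below it. The partner order of 0.095 is small round the birch charge. The maple run's partner yield is 28.4 %, higher than birch's 16.8 %. In the alder run, target reaches a quarter of the substrate charged at 23.5 min, a partner yield of 9.38 %, against 16.0 % at 92 min.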